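We start from late times, where the alpha run stands still: at 10.0 d it holds G 29 % and D 33 %, so G is 0.433 of the reacted D, and this late share is what we carry.

| setting | alpha | delta | gamma | flask |
|---|---|---|---|---|
| D | 0.14 M | 0.22 M | 0.10 M | 0.10 M |
| J | 0.095 M | 0.095 M | 0.048 M | 0.0950 M |
| remark | run made earlier | run made earlier | run made earlier |  |
| time |  |  |  | 15 d |

- alpha (time / d: G / %, D / %): 0.125: 30, 67; 0.333: 48, 38; 0.625: 36, 32; 1.67: 28, 31; 4.00: 30, 33; 10.0: 29, 33
- delta (time / d: G / %, D / %): 0.125: 30, 65; 0.333: 28, 55; 0.625: 22, 56; 1.67: 16, 55; 4.00: 17, 57; 10.0: 14, 56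
- gamma (time / d: G / %, D / %): 0.125: 29, 67; 0.333: 32, 50; 1.04: 20, 52; 3.00: 19, 50; 10.0: 20, 52

(standard deviation of a reading: 1.5 percentage points)



- the moment within 15 d at which there is most G
- the amount of G, in percent of the D charged, at that time

We bracket the peak. J, the limiting reagent, covers 0.950 of this flask's D, which is a loose ceiling. The runs lose D alike at first, and this flask has more J per D, so we expect it to follow alpha at least to alpha's reading of 48 % at 0.333 d, our floor.

D falls at 3.20 d⁻¹, and alpha's excess of G over its late value falls at about 3.42 d⁻¹. The making of G over its loss, reckoned from these alpha readings, is then 1.68 at 0.333 d, above unity, so we reckon G in this flask still rising at that time. We expect the ratio to drift down as D falls, and the peak is where it reaches unity. That puts D below alpha's 38 % there, so we reckon G at the peak under 62.4 %, and the time under 0.935 d, where D at this rate has lost the share that J covers.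

The forecast lies inside, 54 % (49 % to 60 %) at 0.6 d (0.45 d to 0.85 d): “The maximum falls at t ≈ 0.6 d, G ≈ 54%, before J runs out”.

The flask gives 50.7 % at 0.491 d, inside the bracket.

    D ⇌ E + Q (K = 7.10 × 10⁻⁴ M, k = 0.140 h⁻¹)
    J + E → G (k = 4800 M⁻¹ h⁻¹)
    G ⇌ X (K = 1.40, k = 0.0810 h⁻¹)

The forecast's time is 1.22 times that. At 15.0 d this flask has reacted 95.0 % of its D, and the late share gives 41.1 % against the 39.6 % of G it holds. In a neighbouring flask with 0.25 M of D and this flask's J, J covers 38.0 % of the charge, so the same share gives 16.4 %. That neighbouring flask ends with 61.5 % of its D left and G at 15.8 %.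

All runs are calculated with made-up constants, and the scatter is random.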